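## The problem

Target 28 is a germacranolide, numbered here C1 to C15 in the usual way. Its ten-membered carbocycle C1–C10 is spanned by an oxygen bridge from C1 to C4 and fused at C6–C7 to an α-(acetoxymethyl) γ-ylidene butenolide (O, C6, C7, C11, C12, with the exocyclic C5=C6 bond). Seen from the bridge oxygen, it is a nine-membered oxacycle (C1, O, C4 to C10) with a two-carbon strap C2–C3, and closing this medium ring is the central difficulty.

There are four ring stereocentres (1S, 4R, 8R, 10R) and one in the ester (2′R). C4 is quaternary and isolated, so it has to be brought in enantiopure; once it is fixed, C1 follows, because the six-atom chain C5–C10 can only bridge the tetrahydrofuran cis. C8 lies beyond the flat butenolide and cannot be controlled from C4, so it needs reagent control. C10 is α to the masked C1 ketone and can be set in the ring closure or corrected by equilibration through the open keto form.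

The molecule tolerates little. The hemiketal ionises with acid and opens with base. The cross-conjugated dienolide with its allylic C13 acetate is a Michael and SN2′ acceptor that would not survive organometallic or reducing reagents. The chlorohydrin closes to an epoxide with base. Three hydroxyl groups (C13, C8, C1) must end up as acetate, hindered ester and free hemiketal.

The feature that opens the route is that C1 with its hydroxyl, the ring oxygen and the methyl-bearing C4 together are the lactol of a 4-methyl-4-alkyl γ-butyrolactone. The C1–C10 bond can therefore be made by adding a C10 carbanion to that lactone carbonyl, and the tetrahedral adduct is already the hemiketal. The butenolide, in turn, is the oxidised form of a furan whose only free α-position is C12.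

## Retrosynthesis

**Chlorohydrin.** The C3′–Cl bond of 28 is cut first, giving the (S)-2-methylglycidate 27. A free tertiary hydroxy acid is awkward to couple to a hindered alcohol, and a chlorohydrin would not pass the basic steps unchanged; the epoxide has neither problem. The forward step asks only for chloride to attack the unsubstituted epoxide carbon under weakly acidic conditions, which leaves C2′ untouched.

**Butenolide.** No skeletal bond is cut here. The C5=C6 bond of 27 is traced back to the γ-hydroxybutenolide 25, and the lactone carbonyl C12 to the furan 23. The alternative of carrying the dienolide through the synthesis is ruled out by its sensitivity to organometallics and to SmI2. The furan is inert to both, and because C6, C7 and C11 are substituted, singlet oxygen and base can place the carbonyl only at C12. The forward steps must dehydrate the C6 hydroxyl without disturbing the C1 hemiketal.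

**Acyl groups.** The C8 ester of 23 is cut to alcohol 19 and acid 21 (from its commercial methyl ester 20), and the C13 acetate of 19 to triol 18, which comes from the bis-silyl ether 17. The order (primary acetate first, then the secondary ester, the tertiary hemiketal last and untouched) follows the intrinsic reactivity of the three hydroxyl groups, so a single protecting group type suffices.

**Key cut, C1–C10.** Breaking this bond in 17 and returning C1 to a lactone carbonyl gives the iodo lactone 16. The neighbouring cuts (C8–C9, C9–C10, or C5–C6 at the furan) all leave the hemiketal to be made separately and require a free ten-membered ketone. The C1–C10 cut alone converts the hemiketal into a stable γ-lactone that already holds C4, the ring oxygen and C1 in one ring. Two stereocentres (C1, C10) and the medium ring disappear, and 16 is an open-chain furan with only C4 and C8 defined. The forward reaction must generate a carbanion at C10 that adds once to the lactone and stops.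

**C10 iodide.** The C10–I bond of 16 is traced to the terminal alkene 15 by Markovnikov hydroiodination. Either C10 epimer will do, since the centre passes through a configurationally labile organometallic.

**C5–C6.** Cutting between the furan and C5 divides 15 into the bromofuran 13 and the epoxy ester 5. Adding a furyl metal to an aldehyde at C5 would leave a furfurylic hydroxyl to be removed. The epoxide instead delivers C5 as CH2, and its oxygen becomes the lactone oxygen on C4 when the intermediate hydroxy ester 14 cyclises. The forward step needs a furyl nucleophile that opens the epoxide at its CH2 terminus faster than it attacks the ester, which points to copper catalysis.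

**C4 from the chiral pool.** Epoxy ester 5 comes from tosylate 4 by methanolysis and ring closure. Tosylate 4 comes from alcohol 3, and 3 from the lactone acid 2, which is (R)-linalool 1 with both alkenes cleaved. The C4–O bond of 28 is the C3–O bond of 1 and is never broken; the vinyl group of 1 becomes C5 and the prenyl chain becomes C3, C2 and C1.

**Furan fragment.** Silyl ether 13 comes from the homoallylic alcohol 12, whose C8–C9 bond is cut to the aldehyde 10 and allylboronate 11, so a chiral catalyst sets C8. The bromine in 10 marks the furan carbon next to the formyl group (the later C6). It is placed by metalating aldehyde 8 under the direction of its own α-amino alkoxide 9, which settles the regiochemistry that a symmetric furan would otherwise leave open. Aldehyde 8 comes from the monosilyl ether 7 of the commercial, symmetric diol 6, so the two hydroxymethyl groups are told apart in the first step and become C13 and C8.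

## Roads not taken

**Alternative 1:** Build the bare skeleton first and oxidise last. The cut removes both C–O bonds at C8 and C13 and leads back to the 8,13-dideoxy tricycle A1. In the forward direction SeO2 with tert-butyl hydroperoxide would hydroxylate the ring CH2 at C8 and the C13 methyl by ene reaction and [2,3] shift, giving diol A2.
- Merits: no protecting groups until the end, and the primary and secondary hydroxyls of A2 are easy to tell apart, so the finish would be shorter than the one chosen here.
- Weak points: the alkene C7=C11 that must undergo the ene reaction is the electron-poor α,β-bond of a dienolide, which is a poor partner for an electrophilic selenium reagent. Two positions must be oxidised once each without going on to aldehyde or ketone. The face selectivity at C8 rests on the conformation of the bridged ring, and the hemiketal and the enol-lactone must survive the oxidant.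
- Comparison: this road says nothing about how the bridged ring of A1 is closed, so the central difficulty remains. The chosen plan spends four extra steps on silyl groups and acylations, but in return C8 is set by a catalyst and the C13 oxygen comes from the starting diol 6.

**Alternative 2:** Ring expansion by anionic oxy-Cope rearrangement. The cut is C3–C4 and leads back to a butenolide-fused cyclohexanol A3 with a vinyl group on C1 and an enol-ether alkenyl group on C6. The potassium alkoxide (KH, 18-crown-6) would rearrange to the ten-membered C1 ketone A4, forming C3–C4, cleaving C1–C6 and creating the C5=C6 ylidene and C4 in one step.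
- Merits: medium carbocycles of exactly this size are made reliably by this reaction class; the ring strain of closure is avoided, and the ylidene geometry comes from the transition state. In precedent for the ring-forming event, this road is stronger than the samarium closure chosen here.
- Weak points: the quaternary C4 is formed at a fully substituted enol-ether terminus, so its configuration depends on a pure enol-ether geometry and a clean chair preference. The potassium alkoxide sits next to a butenolide whose acyloxy group at C6 is allylic, so acyl transfer, retro-aldol cleavage and elimination compete. A3 is a densely functionalised bicycle with four stereocentres whose own synthesis would be long. The PMB ether on C4 must later be removed oxidatively beside the dienolide.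
- Comparison: the chosen plan gives up the precedent for the ring closure. It gains a C4 centre taken unchanged from linalool, a convergent assembly from two simple fragments, and a furan in place of the butenolide during all strongly basic or reducing steps.

**Alternative 3:** Biomimetic elimination and transannular hemiketalisation. The cuts are the O–C1 bond and the C5=C6 double bond, leading back to the 4,5-epoxy-1-oxo germacranolide A5. DBU would remove H6; the oxidofuran would expel the epoxide oxygen from C5, and the freed C4 alkoxide would add across the ring to the C1 ketone, giving A6.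
- Merits: one step makes the ylidene, the tetrahydrofuran bridge and C1, with C4 retained from the epoxide. A6 is the same compound as 27 of the chosen route, one step from the target. For the last stage this road is shorter and probably closer to how the compound arises in the plant than the furan oxidation and dehydration used here.
- Weak points: A5 is itself a fully functionalised ten-membered germacranolide with a ketone, a trisubstituted epoxide, a butenolide and the labile C13 acetate. Making that carbocycle is the entire problem, only moved one step back, and the allylic acetate and the glycidate must survive DBU.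
- Comparison: the chosen plan reaches the same penultimate compound without ever needing a free ten-membered ring, because the lactone templates a nine-membered closure. It pays with two steps (photooxygenation, dehydration) where this road needs one.

Key step: step 12

Assumption: the 10R configuration is taken to be the more stable one in the bridged hemiketal, so that a 10S isomer, if formed in step 12, can be converged by base through the open C1 ketone. TBS stands for tert-butyldimethylsilyl.

## Route

Step 1
Reactants: 1 (R)-(−)-linalool
Product: 2 (2R)-2-methyl-5-oxooxolane-2-carboxylic acid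
Conditions: RuCl3 (cat.), NaIO4, CCl4/MeCN/H2O, rt
Reagents that add atoms: sodium periodate, [Na+].[O-]I(=O)(=O)=O; water, O
Why: RuO4-catalysed oxidative cleavage of both alkenes to carboxylic acids; the electron-rich trisubstituted alkene reacts first and its acid lactonises onto the tertiary alcohol, which shields the α-hydroxy acid unit from further cleavage. The carbinol carbon (the later C4) is not touched, so R is carried over.

Step 2
Reactants: 2 (2R)-2-methyl-5-oxooxolane-2-carboxylic acid
Product: 3 (5R)-5-(hydroxymethyl)-5-methyloxolan-2-one
Conditions: BH3·SMe2, THF, 0 °C to rt; MeOH quench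
Reagents that add atoms: none
Why: Chemoselective borane reduction of a carboxylic acid (through its acyloxyborane) in the presence of a γ-lactone, as established for the parent 5-oxooxolane-2-carboxylic acid.

Step 3
Reactants: 3 (5R)-5-(hydroxymethyl)-5-methyloxolan-2-one
Product: 4 [(2R)-2-methyl-5-oxooxolan-2-yl]methyl 4-methylbenzenesulfonate
Conditions: TsCl, pyridine, DMAP (cat.), CH2Cl2, 0 °C to rt
Reagents that add atoms: 4-methylbenzenesulfonyl chloride, Cc1ccc(cc1)S(=O)(=O)Cl
Why: Sulfonylation of a primary alcohol; no stereocentre is involved.

Step 4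
Reactants: 4 [(2R)-2-methyl-5-oxooxolan-2-yl]methyl 4-methylbenzenesulfonate
Product: 5 methyl 3-[(2R)-2-methyloxiran-2-yl]propanoate
Conditions: NaOMe, MeOH, 0 °C to rt
Reagents that add atoms: sodium methoxide, C[O-].[Na+]
Why: Methanolysis of the lactone frees the tertiary alkoxide, which displaces the neighbouring tosylate irreversibly (intramolecular Williamson reaction, 3-exo-tet), as known for the lower homologue. The C–O bond at the quaternary carbon is retained, so the epoxide is 2R.

Step 5
Reactants: 6 furan-3,4-diyldimethanol
Product: 7 [4-({[tert-butyl(dimethyl)silyl]oxy}methyl)furan-3-yl]methanol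
Conditions: NaH (1.0 equiv), THF, 0 °C; TBSCl (1.0 equiv), rt
Reagents that add atoms: tert-butyl(chloro)dimethylsilane, CC(C)(C)[Si](C)(C)Cl
Why: Monosilylation of a symmetric diol through its sparingly soluble monosodium alkoxide. The silylated arm becomes C13, the free arm C8.

Step 6
Reactants: 7 [4-({[tert-butyl(dimethyl)silyl]oxy}methyl)furan-3-yl]methanol
Product: 8 4-({[tert-butyl(dimethyl)silyl]oxy}methyl)furan-3-carbaldehyde
Conditions: MnO2, CH2Cl2, rt
Reagents that add atoms: none
Why: MnO2 oxidation of a heterobenzylic (furylmethyl) alcohol to the aldehyde; silyl ether and furan are inert.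

Step 7
Reactants: 8 4-({[tert-butyl(dimethyl)silyl]oxy}methyl)furan-3-carbaldehyde
Product: 10 2-bromo-4-({[tert-butyl(dimethyl)silyl]oxy}methyl)furan-3-carbaldehyde, via lithium α-amino alkoxide 9 (not isolated)
Conditions: LiN(Me)CH2CH2NMe2, THF, −78 °C; n-BuLi, −78 to −20 °C; BrCCl2CCl2Br, −78 °C to rt; aq. NH4Cl
Reagents that add atoms: lithium N,N,N′-trimethylethylenediamide, [Li]N(C)CCN(C)C (in 9 only); 1,2-dibromo-1,1,2,2-tetrachloroethane, BrC(Cl)(Cl)C(Cl)(Cl)Br
Why: In situ protection of the aldehyde as its α-amino alkoxide and directed ortho-lithiation: the chelating diamine arm brings n-BuLi to the furan carbon next to the masked formyl group (the later C6) and not to the one next to the silyloxymethyl group. Electrophilic bromination and hydrolysis on work-up return the aldehyde.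

Step 8
Reactants: 10 2-bromo-4-({[tert-butyl(dimethyl)silyl]oxy}methyl)furan-3-carbaldehyde; 11 allylboronic acid pinacol ester
Product: 12 (1R)-1-[2-bromo-4-({[tert-butyl(dimethyl)silyl]oxy}methyl)furan-3-yl]but-3-en-1-ol
Conditions: (R)-TRIP phosphoric acid (5 mol%), toluene, −30 °C
Reagents that add atoms: allylboronic acid pinacol ester (11), C=CCB1OC(C)(C)C(C)(C)O1
Why: Chiral phosphoric acid-catalysed allylboration through a closed chair transition state with the catalyst hydrogen-bonded to the boronate oxygen. The (R)-catalyst is expected to deliver the allyl group to the Re face and give the 8R alcohol; the sense would be checked by Mosher ester analysis.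

Step 9
Reactants: 12 (1R)-1-[2-bromo-4-({[tert-butyl(dimethyl)silyl]oxy}methyl)furan-3-yl]but-3-en-1-ol
Product: 13 2-bromo-3-[(1R)-1-{[tert-butyl(dimethyl)silyl]oxy}but-3-en-1-yl]-4-({[tert-butyl(dimethyl)silyl]oxy}methyl)furan
Conditions: TBSOTf, 2,6-lutidine, CH2Cl2, −78 to 0 °C
Reagents that add atoms: tert-butyldimethylsilyl trifluoromethanesulfonate, CC(C)(C)[Si](C)(C)OS(=O)(=O)C(F)(F)F
Why: Silylation of a hindered secondary alcohol with the silyl triflate. The ether removes the acidic proton that would quench the C10 carbanion in step 12.

Step 10
Reactants: 13 2-bromo-3-[(1R)-1-{[tert-butyl(dimethyl)silyl]oxy}but-3-en-1-yl]-4-({[tert-butyl(dimethyl)silyl]oxy}methyl)furan; 5 methyl 3-[(2R)-2-methyloxiran-2-yl]propanoate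
Product: 15 (5R)-5-({3-[(1R)-1-(TBSO)but-3-en-1-yl]-4-(TBSOCH2)furan-2-yl}methyl)-5-methyloxolan-2-one, via hydroxy ester 14 (not isolated)
Conditions: 13, n-BuLi, Et2O, −78 °C; MgBr2·OEt2; CuI (10 mol%), 5, THF, −40 to 0 °C, then rt; aq. NH4Cl
Reagents that add atoms: methyl 3-[(2R)-2-methyloxiran-2-yl]propanoate (5), COC(=O)CC[C@]1(C)CO1
Why: Bromine–lithium exchange, transmetalation to magnesium and copper-catalysed SN2 opening of the epoxide at its unsubstituted carbon form C5–C6. The tertiary alkoxide then closes onto the methyl ester (5-exo-trig lactonisation), as in the known conversion of 4,5-epoxy esters into γ-lactones. C4 is not a reaction centre and stays R.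

Step 11
Reactants: 15 (5R)-5-({3-[(1R)-1-(TBSO)but-3-en-1-yl]-4-(TBSOCH2)furan-2-yl}methyl)-5-methyloxolan-2-one
Product: 16 (5R)-5-({3-[(1R)-1-(TBSO)-3-iodobutyl]-4-(TBSOCH2)furan-2-yl}methyl)-5-methyloxolan-2-one (both C10 epimers)
Conditions: Co(acac)2 (25 mol%), t-BuOOH, Et3SiH, CH2I2, n-PrOH, rt
Reagents that add atoms: diiodomethane, ICI
Why: Markovnikov hydroiodination by metal-hydride hydrogen atom transfer (Mukaiyama-type): a cobalt hydride delivers a hydrogen atom to the terminal carbon and the secondary C10 radical abstracts iodine from CH2I2. The neutral conditions spare furan, lactone and silyl ethers, and both C10 epimers serve because the centre is reset in step 12.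

Step 12
Reactants: 16 (5R)-5-({3-[(1R)-1-(TBSO)-3-iodobutyl]-4-(TBSOCH2)furan-2-yl}methyl)-5-methyloxolan-2-one
Product: 17 (1S,4R,8R,10R)-8,13-bis(TBSO)-1-hydroxy-1,4-epoxy furanogermacrane (furan-fused bridged hemiketal)
Conditions: SmI2 (2.5 equiv), NiI2 (2 mol%), THF, 0 °C, slow addition of 16 at high dilution; aq. NH4Cl
Reagents that add atoms: none
Why: Proposed new method: SmI2 with catalytic NiI2 reduces the secondary C10–I bond to the radical and then to the organosamarium, which adds to the lactone carbonyl C1; the resulting samarium 2-oxidotetrahydrofuran is the salt of the hemiketal and is protonated on work-up, the closest known reaction type being the SmI2-promoted intramolecular Barbier-type acyl substitution of iodoalkyl esters and lactones together with organometallic additions to γ-lactones that stop at the lactol. The nine-membered oxacycle (C1, O, C4 to C10) closes by a 9-exo-trig addition to the carbonyl, helped by the lactone, which already holds C4, the ring oxygen and C1 in one five-membered ring, and by the furan, which keeps C5 to C8 in one plane. C1 is controlled by C4: the six-atom chain C5 to C10 can only span the tetrahydrofuran cis, which places the hydroxyl on the other face (1S). C10 comes from a configurationally labile organosamarium and is set in the ring-closing transition state, where the C14 methyl is expected to point away from the bridge and from the C8 silyl ether (10R). The step needs reduction of C–I in preference to the lactone, addition faster than protonation, and a tetrahedral adduct that does not collapse: divalent samarium without HMPA leaves lactones, silyl ethers and the furan alone, slow addition at high dilution keeps the carbanion from proton donors and from other molecules, and the bridged samarium alkoxide has little drive to open to a ten-membered ketone. The furan is used precisely because the butenolide it replaces would be reduced.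

Step 13
Reactants: 17 (1S,4R,8R,10R)-8,13-bis(TBSO)-1-hydroxy-1,4-epoxy furanogermacrane
Product: 18 (1S,4R,8R,10R)-1,8,13-trihydroxy-1,4-epoxy furanogermacrane
Conditions: TBAF, AcOH, THF, 0 °C to rt
Reagents that add atoms: none
Why: Fluoride cleavage of both silyl ethers; buffering with acetic acid keeps the hemiketal from opening as its alkoxide.

Step 14
Reactants: 18 (1S,4R,8R,10R)-1,8,13-trihydroxy-1,4-epoxy furanogermacrane
Product: 19 (1S,4R,8R,10R)-13-acetoxy-1,8-dihydroxy-1,4-epoxy furanogermacrane
Conditions: AcCl, 2,4,6-collidine, CH2Cl2, −78 °C
Reagents that add atoms: acetyl chloride, CC(=O)Cl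
Why: Kinetically selective acetylation of the primary C13 hydroxyl over the hindered secondary C8 hydroxyl and the tertiary hemiketal hydroxyl with acetyl chloride and a hindered pyridine at low temperature.

Step 15
Reactants: 20 methyl (2S)-2-methyloxirane-2-carboxylate
Product: 21 (2S)-2-methyloxirane-2-carboxylic acid
Conditions: LiOH, THF/H2O, 0 °C; NaHSO4 to pH 3, extraction
Reagents that add atoms: lithium hydroxide, [Li+].[OH-]
Why: Saponification of a methyl ester; at 0 °C hydroxide attacks the ester carbonyl faster than the epoxide, and the quaternary centre is not touched.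

Step 16
Reactants: 19 (1S,4R,8R,10R)-13-acetoxy-1,8-dihydroxy-1,4-epoxy furanogermacrane; 21 (2S)-2-methyloxirane-2-carboxylic acid
Product: 23 (1S,4R,8R,10R)-13-acetoxy-1-hydroxy-8-[(2S)-2-methyloxirane-2-carbonyloxy]-1,4-epoxy furanogermacrane, via mixed anhydride 22 (not isolated)
Conditions: 21, 2,4,6-Cl3C6H2COCl, Et3N, THF, 0 °C; then 19, DMAP, toluene, rt
Reagents that add atoms: (2S)-2-methyloxirane-2-carboxylic acid (21), OC(=O)[C@@]1(C)OC1; 2,4,6-trichlorobenzoyl chloride, O=C(Cl)c1c(Cl)cc(Cl)cc1Cl (in 22 only)
Why: Yamaguchi esterification: DMAP attacks the mixed anhydride at the less hindered glycidoyl carbonyl and the acylpyridinium acylates the secondary C8 hydroxyl, while the tertiary hemiketal hydroxyl is too hindered. The epoxide carries the later chlorohydrin without a free hydroxyl.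

Step 17
Reactants: 23 (1S,4R,8R,10R)-13-acetoxy-1-hydroxy-8-[(2S)-2-methyloxirane-2-carbonyloxy]-1,4-epoxy furanogermacrane
Product: 25 (1S,4R,8R,10R)-13-acetoxy-1,6-dihydroxy-8-[(2S)-2-methyloxirane-2-carbonyloxy]-1,4-epoxygermacr-7(11)-en-12,6-olide (C6 epimers), via furan endoperoxide 24 (not isolated)
Conditions: O2, visible light, tetraphenylporphyrin (cat.), iPr2NEt, CH2Cl2, −78 °C to rt
Reagents that add atoms: dioxygen, O=O
Why: [4+2] Cycloaddition of singlet oxygen to the furan, then base-induced Kornblum–DeLaMare-type fragmentation of the endoperoxide. Only C12 carries a hydrogen, so the carbonyl can only form at C12 and the hydroxyl at C6; both C6 epimers lead on.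

Step 18
Reactants: 25 (1S,4R,8R,10R)-13-acetoxy-1,6-dihydroxy-8-[(2S)-2-methyloxirane-2-carbonyloxy]-1,4-epoxygermacr-7(11)-en-12,6-olide
Product: 27 (1S,4R,5E,8R,10R)-13-acetoxy-1-hydroxy-8-[(2S)-2-methyloxirane-2-carbonyloxy]-1,4-epoxygermacra-5,7(11)-dien-12,6-olide, via C6 acetate 26 (not isolated)
Conditions: Ac2O, Et3N, DMAP (cat.), CH2Cl2, 0 °C to rt
Reagents that add atoms: acetic anhydride, CC(=O)OC(C)=O (in 26 only)
Why: Dehydration of a γ-hydroxybutenolide to the γ-ylidene butenolide: the acidic pseudo-acid hydroxyl at C6 is acetylated and acetic acid is lost across C5–C6 under the basic conditions. The nine-membered ring allows only the geometry with C4 and C7 cis on the double bond (5E), and the tertiary C1 hydroxyl is expected to stay unacylated.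

Step 19
Reactants: 27 (1S,4R,5E,8R,10R)-13-acetoxy-1-hydroxy-8-[(2S)-2-methyloxirane-2-carbonyloxy]-1,4-epoxygermacra-5,7(11)-dien-12,6-olide
Product: 28 CNP0414417.2, (1S,4R,5E,8R,10R)-13-acetoxy-8-[(2R)-3-chloro-2-hydroxy-2-methylpropanoyloxy]-1-hydroxy-1,4-epoxygermacra-5,7(11)-dien-12,6-olide
Conditions: LiCl, AcOH, THF, rt
Reagents that add atoms: lithium chloride, [Li+].[Cl-]
Why: Regioselective opening of the epoxide by chloride at the unsubstituted carbon (SN2, lithium halide with acetic acid). The C2′–O bond is not broken, so the (S)-glycidate becomes the (R)-chlorohydrin only through the change in priorities.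

## Compound list

1 | (R)-(−)-linalool, (3R)-3,7-dimethylocta-1,6-dien-3-ol | C=C[C@](C)(O)CCC=C(C)C | starting material
2 | (2R)-2-methyl-5-oxooxolane-2-carboxylic acid | OC(=O)[C@@]1(C)CCC(=O)O1 | intermediate
3 | (5R)-5-(hydroxymethyl)-5-methyloxolan-2-one | OC[C@@]1(C)CCC(=O)O1 | intermediate
4 | [(2R)-2-methyl-5-oxooxolan-2-yl]methyl 4-methylbenzenesulfonate | Cc1ccc(cc1)S(=O)(=O)OC[C@@]1(C)CCC(=O)O1 | intermediate
5 | methyl 3-[(2R)-2-methyloxiran-2-yl]propanoate | COC(=O)CC[C@]1(C)CO1 | intermediate
6 | furan-3,4-diyldimethanol | OCc1cocc1CO | starting material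
7 | [4-({[tert-butyl(dimethyl)silyl]oxy}methyl)furan-3-yl]methanol | CC(C)(C)[Si](C)(C)OCc1cocc1CO | intermediate
8 | 4-({[tert-butyl(dimethyl)silyl]oxy}methyl)furan-3-carbaldehyde | CC(C)(C)[Si](C)(C)OCc1cocc1C=O | intermediate
9 | lithium α-amino alkoxide of 8 with N,N,N′-trimethylethylenediamine (not isolated) | CC(C)(C)[Si](C)(C)OCc1cocc1C(O[Li])N(C)CCN(C)C | intermediate
10 | 2-bromo-4-({[tert-butyl(dimethyl)silyl]oxy}methyl)furan-3-carbaldehyde | CC(C)(C)[Si](C)(C)OCc1coc(Br)c1C=O | intermediate
11 | allylboronic acid pinacol ester | C=CCB1OC(C)(C)C(C)(C)O1 | starting material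
12 | (1R)-1-[2-bromo-4-({[tert-butyl(dimethyl)silyl]oxy}methyl)furan-3-yl]but-3-en-1-ol | CC(C)(C)[Si](C)(C)OCc1coc(Br)c1[C@H](O)CC=C | intermediate
13 | 2-bromo-3-[(1R)-1-{[tert-butyl(dimethyl)silyl]oxy}but-3-en-1-yl]-4-({[tert-butyl(dimethyl)silyl]oxy}methyl)furan | CC(C)(C)[Si](C)(C)OCc1coc(Br)c1[C@H](O[Si](C)(C)C(C)(C)C)CC=C | intermediate
14 | methyl (4R)-5-{3-[(1R)-1-(TBSO)but-3-en-1-yl]-4-(TBSOCH2)furan-2-yl}-4-hydroxy-4-methylpentanoate (not isolated) | CC(C)(C)[Si](C)(C)OCc1coc(C[C@@](O)(C)CCC(=O)OC)c1[C@H](O[Si](C)(C)C(C)(C)C)CC=C | intermediate
15 | (5R)-5-({3-[(1R)-1-(TBSO)but-3-en-1-yl]-4-(TBSOCH2)furan-2-yl}methyl)-5-methyloxolan-2-one | CC(C)(C)[Si](C)(C)OCc1coc(C[C@@]2(C)CCC(=O)O2)c1[C@H](O[Si](C)(C)C(C)(C)C)CC=C | intermediate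
16 | (5R)-5-({3-[(1R)-1-(TBSO)-3-iodobutyl]-4-(TBSOCH2)furan-2-yl}methyl)-5-methyloxolan-2-one, both C10 epimers | CC(C)(C)[Si](C)(C)OCc1coc(C[C@@]2(C)CCC(=O)O2)c1[C@H](O[Si](C)(C)C(C)(C)C)CC(C)I | intermediate
17 | (1S,4R,8R,10R)-8,13-bis(TBSO)-1-hydroxy-1,4-epoxy furanogermacrane: nine-membered oxacycle C1–O–C4–C5–C6–C7–C8–C9–C10 strapped by C2–C3 between C1 and C4, furan (O, C6, C7, C11, C12) fused at C6–C7, methyls on C4 and C10, CH2OTBS on C11 | CC(C)(C)[Si](C)(C)OCc1coc2c1[C@H](O[Si](C)(C)C(C)(C)C)C[C@@H](C)[C@]3(O)CC[C@@](C)(O3)C2 | intermediate
18 | (1S,4R,8R,10R)-1,8,13-trihydroxy-1,4-epoxy furanogermacrane | OCc1coc2c1[C@H](O)C[C@@H](C)[C@]3(O)CC[C@@](C)(O3)C2 | intermediate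
19 | (1S,4R,8R,10R)-13-acetoxy-1,8-dihydroxy-1,4-epoxy furanogermacrane | CC(=O)OCc1coc2c1[C@H](O)C[C@@H](C)[C@]3(O)CC[C@@](C)(O3)C2 | intermediate
20 | methyl (2S)-2-methyloxirane-2-carboxylate | COC(=O)[C@@]1(C)OC1 | starting material
21 | (2S)-2-methyloxirane-2-carboxylic acid | OC(=O)[C@@]1(C)OC1 | intermediate
22 | (2S)-2-methyloxirane-2-carboxylic 2,4,6-trichlorobenzoic anhydride (not isolated) | Clc1cc(Cl)c(C(=O)OC(=O)[C@@]2(C)OC2)c(Cl)c1 | intermediate
23 | (1S,4R,8R,10R)-13-acetoxy-1-hydroxy-8-[(2S)-2-methyloxirane-2-carbonyloxy]-1,4-epoxy furanogermacrane | CC(=O)OCc1coc2c1[C@H](OC(=O)[C@@]4(C)OC4)C[C@@H](C)[C@]3(O)CC[C@@](C)(O3)C2 | intermediate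
24 | 6,12-epidioxide (2,5-endoperoxide of the furan) of 23 (not isolated) | CC(=O)OCC1=C2[C@H](OC(=O)[C@@]4(C)OC4)C[C@@H](C)[C@]3(O)CC[C@@](C)(O3)CC25OOC1O5 | intermediate
25 | (1S,4R,8R,10R)-13-acetoxy-1,6-dihydroxy-8-[(2S)-2-methyloxirane-2-carbonyloxy]-1,4-epoxygermacr-7(11)-en-12,6-olide, C6 epimers | CC(=O)OCC1=C2[C@H](OC(=O)[C@@]4(C)OC4)C[C@@H](C)[C@]3(O)CC[C@@](C)(O3)CC2(O)OC1=O | intermediate
26 | 6-O-acetate of 25 (not isolated) | CC(=O)OCC1=C2[C@H](OC(=O)[C@@]4(C)OC4)C[C@@H](C)[C@]3(O)CC[C@@](C)(O3)CC2(OC(C)=O)OC1=O | intermediate
27 | (1S,4R,5E,8R,10R)-13-acetoxy-1-hydroxy-8-[(2S)-2-methyloxirane-2-carbonyloxy]-1,4-epoxygermacra-5,7(11)-dien-12,6-olide | CC(=O)OCC1=C2/C(=C\[C@@]3(C)CC[C@](O)(O3)[C@H](C)C[C@H]2OC(=O)[C@@]4(C)OC4)OC1=O | intermediate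
28 | CNP0414417.2, (1S,4R,5E,8R,10R)-13-acetoxy-8-[(2R)-3-chloro-2-hydroxy-2-methylpropanoyloxy]-1-hydroxy-1,4-epoxygermacra-5,7(11)-dien-12,6-olide | CC(=O)OCC1=C2/C(=C\[C@@]3(C)CC[C@](O)(O3)[C@H](C)C[C@H]2OC(=O)[C@@](C)(O)CCl)OC1=O | target

## Step count and risk

Total: 19 steps. Longest linear sequence: 14 steps, from diol 6 through steps 5–14 and 16–19. The linalool branch (steps 1–4) joins at step 10 and the glycidic acid (step 15) at step 16.

**Step 12 (key step).** Three things are most likely to go wrong: protonation of the C10 organosamarium before it reaches the lactone (net loss of iodine); collapse of the adduct and further reduction of the liberated ketone; and poor facial selectivity at C10 during ring closure. The last would be addressed by equilibrating the product with DBU through its open C1 ketone.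

**Step 10.** The furyl group may transfer sluggishly from copper, the organometallic may attack the methyl ester, or the C8 silyl group may migrate to the lithiated carbon before transmetalation. The fallback forms C5–C6 by carbonyl addition. Alcohol 3 is oxidised (Dess–Martin periodinane) to the lactone aldehyde F1. The furylmagnesium species from 13 adds to it at −78 °C to give the C5 carbinol F2. This is converted with 1,1′-thiocarbonyldiimidazole into the thiocarbonylimidazolide F3 and deoxygenated with Bu3SnH (Barton–McCombie), coming back at 15.

**Step 11.** Hydrogen atom transfer may simply reduce the alkene, or the radical chain may abstract furfurylic hydrogen. The fallback sets out from 15: Mukaiyama hydration (Co(acac)2, PhSiH3, O2) gives the C10 alcohol F4, and an Appel reaction (I2, PPh3, imidazole) comes back at 16.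

**Step 18.** Acylation or ionisation may occur at the C1 hemiketal instead of C6, or the elimination may stall at the C6 acetate. The fallback sets out from 23 and avoids the hydroxybutenolide. Photooxygenation in methanol without base gives the 6-methoxy 12-hydroperoxide F5. Ac2O and pyridine then dehydrate the hydroperoxide to the lactone carbonyl (Kornblum–DeLaMare) and the resulting pseudo-ester loses methanol, coming back at 27.

**Step 7.** Metalation may occur at the furan carbon next to the silyloxymethyl group. The fallback sets out from alcohol 7: its lithium alkoxide (n-BuLi, two equivalents) directs lithiation to the adjacent ring carbon, BrCCl2CCl2Br gives the bromo alcohol F6, and MnO2 comes back at 10.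

**Step 8.** The aldehyde is flanked by two ring substituents, so enantioselectivity may erode. The fallback sets out from 12 of insufficient purity: oxidation (Dess–Martin periodinane) gives the allyl ketone F7, and Corey–Bakshi–Shibata reduction with BH3·SMe2 and the (S)-methyl oxazaborolidine returns 12.

## Further compounds

F1 | step 10 | (2R)-2-methyl-5-oxooxolane-2-carbaldehyde | O=C[C@@]1(C)CCC(=O)O1
F2 | step 10 | (5R)-5-[{3-[(1R)-1-(TBSO)but-3-en-1-yl]-4-(TBSOCH2)furan-2-yl}(hydroxy)methyl]-5-methyloxolan-2-one, C5 epimers | CC(C)(C)[Si](C)(C)OCc1coc(C(O)[C@@]2(C)CCC(=O)O2)c1[C@H](O[Si](C)(C)C(C)(C)C)CC=C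
F3 | step 10 | O-imidazole-1-carbothioate of F2 | CC(C)(C)[Si](C)(C)OCc1coc(C(OC(=S)n3ccnc3)[C@@]2(C)CCC(=O)O2)c1[C@H](O[Si](C)(C)C(C)(C)C)CC=C
F4 | step 11 | (5R)-5-({3-[(1R)-1-(TBSO)-3-hydroxybutyl]-4-(TBSOCH2)furan-2-yl}methyl)-5-methyloxolan-2-one, C10 epimers | CC(C)(C)[Si](C)(C)OCc1coc(C[C@@]2(C)CCC(=O)O2)c1[C@H](O[Si](C)(C)C(C)(C)C)CC(C)O
F5 | step 18 | 6-methoxy 12-hydroperoxy 6,12-dihydrofuran derived from 23 | CC(=O)OCC1=C2[C@H](OC(=O)[C@@]4(C)OC4)C[C@@H](C)[C@]3(O)CC[C@@](C)(O3)CC2(OC)OC1OO
F6 | step 7 | [2-bromo-4-({[tert-butyl(dimethyl)silyl]oxy}methyl)furan-3-yl]methanol | CC(C)(C)[Si](C)(C)OCc1coc(Br)c1CO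
F7 | step 8 | 1-[2-bromo-4-({[tert-butyl(dimethyl)silyl]oxy}methyl)furan-3-yl]but-3-en-1-one | CC(C)(C)[Si](C)(C)OCc1coc(Br)c1C(=O)CC=C
A1 | alternative 1 | 8,13-dideoxy tricycle, (1S,4R,5E,10R)-1-hydroxy-1,4-epoxygermacra-5,7(11)-dien-12,6-olide | CC1=C2/C(=C\[C@@]3(C)CC[C@](O)(O3)[C@H](C)CC2)OC1=O
A2 | alternative 1 | 8,13-diol of the tricyclic core | OCC1=C2/C(=C\[C@@]3(C)CC[C@](O)(O3)[C@H](C)C[C@H]2O)OC1=O
A3 | alternative 2 | butenolide-fused 1-vinylcyclohexanol with C6 enol-ether alkenyl group (C1, C6 and enol-ether geometry left open) | CC(C)(C)[Si](C)(C)OCC1=C2C(C=C(C)OCc3ccc(OC)cc3)(OC1=O)C(O)(C=C)[C@H](C)C[C@H]2O[Si](C)(C)C(C)(C)C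
A4 | alternative 2 | ten-membered C1 ketone with C4 PMB ether and ylidene butenolide | CC(C)(C)[Si](C)(C)OCC1=C2/C(=C\[C@@](OCc3ccc(OC)cc3)(C)CCC(=O)[C@H](C)C[C@H]2O[Si](C)(C)C(C)(C)C)OC1=O
A5 | alternative 3 | 13-acetoxy-4,5-epoxy-1-oxo-8-[(2S)-2-methyloxirane-2-carbonyloxy]germacr-7(11)-en-12,6-olide (C5 and C6 left open) | CC(=O)OCC1=C2C(C3O[C@]3(C)CCC(=O)[C@H](C)C[C@H]2OC(=O)[C@@]4(C)OC4)OC1=O
A6 | alternative 3 | bridged hemiketal ylidene butenolide with 8-(2-methylglycidate) ester (identical with 27) | CC(=O)OCC1=C2/C(=C\[C@@]3(C)CC[C@](O)(O3)[C@H](C)C[C@H]2OC(=O)[C@@]4(C)OC4)OC1=O
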